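Everything rests on opening ring B at its tetrasubstituted C2=C3 alkene, which lies next to the quaternary C1 (CMe2) of the cis-hexahydronaphthalene; that adjacency is the feature exploited. Delivering the second C1 methyl as a cuprate to a C1=C2 alkylidene phosphonoacetate attached to C8a creates a C2 phosphonate carbanion, which olefinates the C3 methyl ketone on the cis C4a arm. One operation forms C1–CH3 and C2=C3 and closes ring B. The precursor is a cis-1,2-disubstituted 4-methylcyclohexene (ring A) set by an auxiliary-controlled Diels–Alder reaction. The C2 ester then becomes a phosphonium salt that is joined to an enantiopure 6-formyl-1,2-dioxane.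

Key step: step 11

Assumption: the carbinol centre of 1 is erased in step 10, so either enantiomer or the racemate would serve; the S enantiomer is used only so that 2–17 are single stereoisomers (ring atoms are labelled C1–C8a as in the hexahydronaphthalene of the target).

Step 1
Reactants: 1 (S)-pent-4-yn-2-ol
Product: 2 (S)-tert-butyldimethyl(pent-4-yn-2-yloxy)silane
Conditions: TBSCl, imidazole, DMF, 0 °C → rt
Reagents that add atoms: tert-butyldimethylsilyl chloride, CC(C)(C)[Si](C)(C)Cl
Why: Imidazole-promoted silyl ether formation masks the oxygen of the future C3 ketone through the organometallic and Lewis-acid steps and touches no stereocentre.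

Step 2
Reactants: 2 (S)-tert-butyldimethyl(pent-4-yn-2-yloxy)silane; 3 2-bromopropene
Product: 5 (S,E)-tert-butyldimethyl[(6-methylhepta-4,6-dien-2-yl)oxy]silane, via E-alkenylboronate 4 (not isolated)
Conditions: HBpin, Cp2ZrHCl (10 mol%), Et3N (10 mol%), neat, 60 °C; then 3, PdCl2(dppf) (3 mol%), aq K3PO4, THF, 50 °C
Reagents that add atoms: pinacolborane, [H]B1OC(C)(C)C(C)(C)O1 (its boryl group is carried only by 4)
Why: Zirconium-catalysed syn hydroboration puts boron on the alkyne terminus, and Suzuki–Miyaura coupling with retention then gives the E-diene that an endo Diels–Alder reaction needs for a cis product.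

Step 3
Reactants: 6 (R)-4-benzyl-1,3-oxazolidin-2-one; 7 acryloyl chloride
Product: 8 (R)-3-acryloyl-4-benzyl-1,3-oxazolidin-2-one
Conditions: MeMgBr, THF, 0 °C; 7, −78 → 0 °C
Reagents that add atoms: none
Why: N-acylation of the magnesium salt of the oxazolidinone gives the chiral acrylimide without touching its stereocentre.

Step 4
Reactants: 5 (S,E)-silyloxy diene; 8 (R)-3-acryloyl-4-benzyl-1,3-oxazolidin-2-one
Product: 9 cis-(1S,2R)-2-[(2S)-2-(tert-butyldimethylsilyloxy)propyl]-4-methylcyclohex-3-ene-1-carbonyl imide of (R)-4-benzyloxazolidinone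
Conditions: Et2AlCl (1.4 equiv), CH2Cl2, −100 → −78 °C; 1 M HCl
Reagents that add atoms: none
Why: In this oxazolidinone auxiliary-controlled Diels–Alder reaction, excess Et2AlCl locks 8 as a cationic s-cis chelate whose alpha-Si face is covered by the benzyl group, the 1-alkyl and 3-methyl groups of 5 both steer the acyl-bearing carbon to the substituted diene terminus, and endo addition of the E-diene to the open Re face sets C8a as S and C4a as R, that is cis.

Step 5
Reactants: 9 Diels–Alder imide
Product: 11 (1S,2R)-2-[(2S)-2-(tert-butyldimethylsilyloxy)propyl]-4-methylcyclohex-3-ene-1-carboxylic acid, via peroxy acid 10 (not isolated)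
Conditions: LiOH, H2O2, THF/H2O, 0 °C; aq Na2SO3; dilute HCl
Reagents that add atoms: hydrogen peroxide, OO
Why: Lithium hydroperoxide cleavage of an N-acyloxazolidinone attacks the exocyclic carbonyl, is too weakly basic to epimerise C8a, and is followed by sulfite reduction of the percarboxylate before acidification.

Step 6
Reactants: 11 cis carboxylic acid; 12 triethyl phosphonoacetate
Product: 14 ethyl 2-(diethoxyphosphoryl)-3-oxo-3-[(1S,2R)-cyclohexenyl]propanoate (keto–enol mixture), via acyl imidazolide 13 (not isolated)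
Conditions: CDI, THF, rt; then 12, MgCl2, Et3N, THF/MeCN, 0 °C → rt; dilute HCl
Reagents that add atoms: 1,1'-carbonyldiimidazole, O=C(n1ccnc1)n1ccnc1 (its imidazolyl group is carried only by 13)
Why: Magnesium-chelate C-acylation of an active methylene compound (Masamune–Brooks type) builds the C8a–C1–C2 array, keeps the product as its enolate so that C2–H rather than C8a–H is the acidic site, and avoids a Knoevenagel condensation on a hindered, epimerisable methyl ketone.

Step 7
Reactants: 14 acyl phosphonoacetate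
Product: 15 enol triflate at C1 (E/Z mixture)
Conditions: i-Pr2NEt, Tf2O, CH2Cl2, −78 °C
Reagents that add atoms: triflic anhydride, O=S(=O)(OS(=O)(=O)C(F)(F)F)C(F)(F)F
Why: Enol triflate formation by O-sulfonylation of the fully enolised 1,3-dicarbonyl-type compound is fast at low temperature, and the alkene geometry is of no consequence.

Step 8
Reactants: 15 enol triflate
Product: 16 ethyl 2-(diethoxyphosphoryl)-3-{(1S,2R)-2-[(2S)-2-(tert-butyldimethylsilyloxy)propyl]-4-methylcyclohex-3-en-1-yl}but-2-enoate (E/Z mixture)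
Conditions: MeZnCl, Pd(PPh3)4 (5 mol%), THF, 0 °C → rt
Reagents that add atoms: methylzinc chloride, C[Zn]Cl
Why: Negishi cross-coupling of an electron-poor vinyl triflate at zerovalent palladium installs the first C1 methyl, and copper-free MeZnCl does not add to the alkylidene product, so the reaction stops at 16.

Step 9
Reactants: 16 silyl-protected alkylidene phosphonoacetate
Product: 17 ethyl 2-(diethoxyphosphoryl)-3-{(1S,2R)-2-[(2S)-2-hydroxypropyl]-4-methylcyclohex-3-en-1-yl}but-2-enoate
Conditions: HF·pyridine, THF, 0 °C → rt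
Reagents that add atoms: none
Why: Acidic fluoride desilylation avoids the basic media that could deconjugate the alkylidene through the vinylogous C8a–H, and oxa-Michael addition of the freed alcohol to the fully substituted C1 is uphill.

Step 10
Reactants: 17 hydroxy alkylidene phosphonoacetate
Product: 18 ethyl 2-(diethoxyphosphoryl)-3-[(1S,2R)-4-methyl-2-(2-oxopropyl)cyclohex-3-en-1-yl]but-2-enoate (E/Z mixture)
Conditions: Dess–Martin periodinane, CH2Cl2, 0 °C → rt
Reagents that add atoms: none
Why: Dess–Martin oxidation under neutral conditions gives the C3 methyl ketone, erases the spectator carbinol centre and leaves C4a and C8a alone.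

Step 11
Reactants: 18 cis keto alkylidene phosphonoacetate
Product: 20 ethyl (4aR,8aS)-1,1,3,6-tetramethyl-1,4,4a,7,8,8a-hexahydronaphthalene-2-carboxylate, via lithium phosphonate carbanion 19 (not isolated)
Conditions: Me2CuLi (1.1 equiv; CuI + 2 MeLi), Et2O/THF, −78 → 0 °C, then 40 °C; aq NH4Cl
Reagents that add atoms: lithium dimethylcuprate, [Li+].C[Cu-]C
Why: Proposed new method: the soft cuprate adds 1,4 to the doubly activated C1=C2 bond of 18, which lays down the second C1 methyl and leaves the lithium phosphonoacetate carbanion 19 at C2. On warming, 19 attacks the C3 ketone held on the cis C4a arm and the oxaphosphetane expels lithium diethyl phosphate, so the new alkene can only lie between C2 and C3, where the ester keeps it in conjugation. The closest known reaction types are the tandem organocopper addition–Horner–Wadsworth–Emmons olefination of alkylidene phosphonoacetates with added aldehydes and Michael-initiated intramolecular olefinations of vinylphosphonates; capture by a tethered ketone beside a newly made quaternary carbon is the untested part. Ring B closes in a 6-(enolexo)-exo-trig mode. No stereocentre is formed, and C4a and C8a are carried through because the cuprate is too weak a base to remove the vinylogous C8a–H. The step needs attack at the alkylidene before the ketone, which the two acceptor groups on C2, the low temperature and the near-stoichiometric charge of Me2CuLi (spent MeCu is inert to ketones) secure.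

Step 12
Reactants: 20 bicyclic ester
Product: 21 [(4aR,8aS)-1,1,3,6-tetramethyl-1,4,4a,7,8,8a-hexahydronaphthalen-2-yl]methanol
Conditions: DIBAL-H, CH2Cl2, −78 → 0 °C; aq Rochelle salt
Reagents that add atoms: none
Why: DIBAL-H 1,2-reduction of a hindered conjugated ester, as practised on beta-cyclogeranate esters, gives the allylic alcohol and leaves both ring alkenes alone.

Step 13
Reactants: 21 allylic alcohol
Product: 22 {[(4aR,8aS)-1,1,3,6-tetramethyl-1,4,4a,7,8,8a-hexahydronaphthalen-2-yl]methyl}triphenylphosphonium bromide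
Conditions: PPh3·HBr, MeOH, rt
Reagents that add atoms: triphenylphosphonium bromide, [Br-].[PH+](c1ccccc1)(c1ccccc1)c1ccccc1
Why: Direct phosphonium salt formation from an allylic alcohol (ionisation to the allyl cation and capture at its primary end) is the standard entry to beta-cyclogeranyl-type Wittig salts.

Step 14
Reactants: 23 (S)-2-methylglycidol
Product: 24 (R)-(2-methyloxiran-2-yl)methyl 4-toluenesulfonate
Conditions: TsCl, Et3N, DMAP (cat.), CH2Cl2, 0 °C
Reagents that add atoms: 4-toluenesulfonyl chloride, Cc1ccc(cc1)S(=O)(=O)Cl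
Why: Sulfonylation of the primary alcohol breaks no bond at the stereocentre, and the descriptor changes from S to R only through the priority rules.

Step 15
Reactants: 24 (R)-2-methylglycidyl tosylate; 25 allylmagnesium chloride
Product: 27 (R)-2-(but-3-en-1-yl)-2-methyloxirane, via hydroxy tosylate 26 (not isolated)
Conditions: 25, CuI (10 mol%), THF, −40 → 0 °C; aq NH4Cl; crude 26, K2CO3, MeOH, rt
Reagents that add atoms: none
Why: Copper-catalysed Grignard opening at the unhindered oxirane CH2 (the neopentyl-type CH2OTs is inert) followed by Williamson-type closure of the tertiary alkoxide onto CH2OTs shifts the oxirane without breaking the tertiary C–O bond, so the configuration is kept.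

Step 16
Reactants: 27 (R)-2-(but-3-en-1-yl)-2-methyloxirane
Product: 28 (S)-2-hydroperoxy-2-methylhex-5-en-1-ol
Conditions: anhydrous H2O2 in Et2O, H3PMo12O40 (3 mol%), 0 °C → rt
Reagents that add atoms: hydrogen peroxide, OO
Why: Molybdic-acid catalysed perhydrolysis of a 2,2-disubstituted oxirane opens the activated ring at the tertiary carbon from the rear (borderline SN2, as in the acid hydrolysis of such epoxides with inversion), which sets the methyl-bearing dioxane carbon and leaves CH2OH as the later coupling handle.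

Step 17
Reactants: 28 hydroperoxy alcohol
Product: 29 (S)-bis-TBS derivative (silyl ether and silyl peroxide) of 28
Conditions: TBSCl (2.5 equiv), imidazole, DMF, 0 °C → rt
Reagents that add atoms: tert-butyldimethylsilyl chloride, CC(C)(C)[Si](C)(C)Cl
Why: Exhaustive silylation covers both O–H groups, so that no base ever meets a free beta-hydroxy hydroperoxide, which would fragment to ketone and formaldehyde.

Step 18
Reactants: 29 bis-silyl alkene
Product: 30 (4S)-5-(tert-butyldimethylsilyloxy)-4-(tert-butyldimethylsilylperoxy)-4-methylpentanal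
Conditions: O3, pyridine, CH2Cl2, −78 °C
Reagents that add atoms: ozone, [O-][O+]=O
Why: Pyridine-promoted ozonolysis delivers the aldehyde directly without a reducing agent, which spares the silyl peroxide.

Step 19
Reactants: 30 peroxy aldehyde; 31 cis-but-2-ene
Product: 33 (3S,4S,7S)-8-(tert-butyldimethylsilyloxy)-7-(tert-butyldimethylsilylperoxy)-3,7-dimethyloct-1-en-4-ol, via Z-crotylborane 32 (not isolated)
Conditions: 31, n-BuLi, KOt-Bu, THF, −78 → −45 °C; (+)-Ipc2BOMe, −78 °C; BF3·OEt2; 30, −78 °C; HOCH2CH2NH2, Et2O, rt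
Reagents that add atoms: (+)-B-methoxydiisopinocampheylborane, COB([C@H]1C[C@H]2C[C@@H]([C@@H]1C)C2(C)C)[C@H]1C[C@H]2C[C@@H]([C@@H]1C)C2(C)C (its boryl group is carried only by 32)
Why: In this Brown crotylboration through a chair Zimmerman–Traxler transition state, the Z-crotyl geometry gives the syn relation, the Ipc groups derived from (−)-alpha-pinene direct attack to the Re face of 30 so that (3S,4S) is set under reagent control, and the amine work-up needs no oxidant.

Step 20
Reactants: 33 syn homoallylic alcohol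
Product: 34 (3S,4S,7S)-methanesulfonate of 33
Conditions: MsCl, Et3N, CH2Cl2, 0 °C
Reagents that add atoms: methanesulfonyl chloride, CS(=O)(=O)Cl
Why: Mesylation activates the carbinol with retention for the SN2 ring closure, at a carbon that carries no acidifying carbonyl neighbour.

Step 21
Reactants: 34 mesylate
Product: 36 [(3S,6R)-6-[(2S)-but-3-en-2-yl]-3-methyl-1,2-dioxan-3-yl]methanol, via silyl ether 35 (not isolated)
Conditions: TBAF (1.1 equiv), THF, 0 °C; then HF·pyridine, 0 °C → rt
Reagents that add atoms: none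
Why: Fluoride strips the labile peroxy-silyl group first, the peroxide anion displaces the mesylate in a 6-exo-tet intramolecular SN2 alkylation with inversion (this sets the CH–O carbon as R and puts its side chain cis to CH2O), and HF·pyridine then frees the primary alcohol without base.

Step 22
Reactants: 36 vinyl dioxane alcohol
Product: 38 (2R)-2-[(3R,6S)-6-(hydroxymethyl)-6-methyl-1,2-dioxan-3-yl]propanoic acid, via aldehyde 37 (not isolated)
Conditions: O3, pyridine, CH2Cl2, −78 °C; concentrate; NaClO2, NaH2PO4, 2-methylbut-2-ene, t-BuOH/H2O, rt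
Reagents that add atoms: ozone, [O-][O+]=O; sodium chlorite, [Na+].[O-]Cl=O
Why: Ozonolysis of the vinyl group and Pinnick oxidation of the crude aldehyde in buffered medium give the acid without epimerising the alpha centre or eliminating the beta-peroxide, and neither oxidant touches the dialkyl peroxide or the primary alcohol.

Step 23
Reactants: 38 hydroxy acid
Product: 39 methyl (2R)-2-[(3R,6S)-6-(hydroxymethyl)-6-methyl-1,2-dioxan-3-yl]propanoate
Conditions: TMSCHN2, toluene/MeOH, 0 °C
Reagents that add atoms: trimethylsilyldiazomethane, C[Si](C)(C)C=[N+]=[N-]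
Why: Esterification with trimethylsilyldiazomethane is neutral and selective for the acid over the alcohol.

Step 24
Reactants: 39 hydroxy ester
Product: 40 methyl (2R)-2-[(3R,6S)-6-formyl-6-methyl-1,2-dioxan-3-yl]propanoate
Conditions: Dess–Martin periodinane, CH2Cl2, 0 °C → rt
Reagents that add atoms: none
Why: Dess–Martin oxidation gives the non-enolisable alpha-peroxy aldehyde under neutral conditions.

Step 25
Reactants: 22 phosphonium bromide; 40 formyl dioxane
Product: 42 methyl (2R)-2-[(3R,6S)-6-methyl-6-{2-[(4aR,8aS)-1,1,3,6-tetramethyl-1,4,4a,7,8,8a-hexahydronaphthalen-2-yl]ethenyl}-1,2-dioxan-3-yl]propanoate (E/Z mixture), via ylide 41 (not isolated)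
Conditions: 22, NaHMDS, THF, −78 → 0 °C; 40, −78 °C → rt
Reagents that add atoms: none
Why: This Wittig olefination uses a semi-stabilised beta-cyclogeranyl-type ylide that is pre-formed so that no free base meets the peroxide or the ester, the aldehyde cannot enolise, and the alkene geometry is irrelevant because it is reduced next.

Step 26
Reactants: 42 diene ester
Product: 43 methyl (2R)-2-[(3R,6R)-6-methyl-6-{2-[(4aR,8aS)-1,1,3,6-tetramethyl-1,4,4a,7,8,8a-hexahydronaphthalen-2-yl]ethyl}-1,2-dioxan-3-yl]propanoate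
Conditions: KO2CN=NCO2K, AcOH, MeOH/CH2Cl2, 0 °C → rt, portionwise with monitoring
Reagents that add atoms: none
Why: Diimide reduction transfers H2 in a concerted way that leaves O–O bonds intact, and its rate falls steeply with alkene substitution, so the disubstituted side-chain alkene should react before the trisubstituted C5=C6 and the tetrasubstituted C2=C3 bonds.

Step 27
Reactants: 43 saturated methyl ester
Product: 44 (2R)-2-[(3R,6R)-6-methyl-6-{2-[(4aR,8aS)-1,1,3,6-tetramethyl-1,4,4a,7,8,8a-hexahydronaphthalen-2-yl]ethyl}-1,2-dioxan-3-yl]propanoic acid (CNP0122760.1)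
Conditions: LiOH, THF/MeOH/H2O, 0 °C → rt; dilute HCl to pH 3
Reagents that add atoms: lithium hydroxide, [Li+].[OH-]
Why: Saponification by acyl attack of hydroxide at low temperature is faster than alpha-deprotonation, so the alpha-methyl centre and the beta-peroxy linkage should survive.

Compound list
1 | (S)-pent-4-yn-2-ol | C[C@H](O)CC#C | starting material
2 | (S)-tert-butyldimethyl(pent-4-yn-2-yloxy)silane | C[C@H](O[Si](C)(C)C(C)(C)C)CC#C | intermediate
3 | 2-bromopropene | CC(Br)=C | starting material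
4 | (S,E)-tert-butyldimethyl{[5-(4,4,5,5-tetramethyl-1,3,2-dioxaborolan-2-yl)pent-4-en-2-yl]oxy}silane | C[C@H](O[Si](C)(C)C(C)(C)C)C/C=C/B1OC(C)(C)C(C)(C)O1 | intermediate
5 | (S,E)-tert-butyldimethyl[(6-methylhepta-4,6-dien-2-yl)oxy]silane | C[C@H](O[Si](C)(C)C(C)(C)C)C/C=C/C(C)=C | intermediate
6 | (R)-4-benzyl-1,3-oxazolidin-2-one | O=C1N[C@H](Cc2ccccc2)CO1 | starting material
7 | acryloyl chloride | C=CC(=O)Cl | starting material
8 | (R)-3-acryloyl-4-benzyl-1,3-oxazolidin-2-one | C=CC(=O)N1[C@H](Cc2ccccc2)COC1=O | intermediate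
9 | (4R)-4-benzyl-3-{(1S,2R)-2-[(2S)-2-(tert-butyldimethylsilyloxy)propyl]-4-methylcyclohex-3-ene-1-carbonyl}-1,3-oxazolidin-2-one | CC1=C[C@@H](C[C@H](C)O[Si](C)(C)C(C)(C)C)[C@@H](C(=O)N2[C@H](Cc3ccccc3)COC2=O)CC1 | intermediate
10 | (1S,2R)-2-[(2S)-2-(tert-butyldimethylsilyloxy)propyl]-4-methylcyclohex-3-ene-1-carboperoxoic acid | CC1=C[C@@H](C[C@H](C)O[Si](C)(C)C(C)(C)C)[C@@H](C(=O)OO)CC1 | intermediate
11 | (1S,2R)-2-[(2S)-2-(tert-butyldimethylsilyloxy)propyl]-4-methylcyclohex-3-ene-1-carboxylic acid | CC1=C[C@@H](C[C@H](C)O[Si](C)(C)C(C)(C)C)[C@@H](C(=O)O)CC1 | intermediate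
12 | triethyl phosphonoacetate | CCOC(=O)CP(=O)(OCC)OCC | starting material
13 | N-acylimidazole of acid 11 | CC1=C[C@@H](C[C@H](C)O[Si](C)(C)C(C)(C)C)[C@@H](C(=O)n2ccnc2)CC1 | intermediate
14 | ethyl 2-(diethoxyphosphoryl)-3-{(1S,2R)-2-[(2S)-2-(tert-butyldimethylsilyloxy)propyl]-4-methylcyclohex-3-en-1-yl}-3-oxopropanoate (C2 labile, keto–enol) | CC1=C[C@@H](C[C@H](C)O[Si](C)(C)C(C)(C)C)[C@@H](C(=O)C(C(=O)OCC)P(=O)(OCC)OCC)CC1 | intermediate
15 | ethyl 2-(diethoxyphosphoryl)-3-{(1S,2R)-2-[(2S)-2-(tert-butyldimethylsilyloxy)propyl]-4-methylcyclohex-3-en-1-yl}-3-(trifluoromethylsulfonyloxy)prop-2-enoate (E/Z) | CC1=C[C@@H](C[C@H](C)O[Si](C)(C)C(C)(C)C)[C@@H](C(OS(=O)(=O)C(F)(F)F)=C(C(=O)OCC)P(=O)(OCC)OCC)CC1 | intermediate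
16 | ethyl 2-(diethoxyphosphoryl)-3-{(1S,2R)-2-[(2S)-2-(tert-butyldimethylsilyloxy)propyl]-4-methylcyclohex-3-en-1-yl}but-2-enoate (E/Z) | CC1=C[C@@H](C[C@H](C)O[Si](C)(C)C(C)(C)C)[C@@H](C(C)=C(C(=O)OCC)P(=O)(OCC)OCC)CC1 | intermediate
17 | ethyl 2-(diethoxyphosphoryl)-3-{(1S,2R)-2-[(2S)-2-hydroxypropyl]-4-methylcyclohex-3-en-1-yl}but-2-enoate (E/Z) | CC1=C[C@@H](C[C@H](C)O)[C@@H](C(C)=C(C(=O)OCC)P(=O)(OCC)OCC)CC1 | intermediate
18 | ethyl 2-(diethoxyphosphoryl)-3-[(1S,2R)-4-methyl-2-(2-oxopropyl)cyclohex-3-en-1-yl]but-2-enoate (E/Z) | CC1=C[C@@H](CC(C)=O)[C@@H](C(C)=C(C(=O)OCC)P(=O)(OCC)OCC)CC1 | intermediate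
19 | lithium salt of the C2 carbanion of ethyl 2-(diethoxyphosphoryl)-3-methyl-3-[(1S,2R)-4-methyl-2-(2-oxopropyl)cyclohex-3-en-1-yl]butanoate | CC1=C[C@@H](CC(C)=O)[C@@H](C(C)(C)[C-](C(=O)OCC)P(=O)(OCC)OCC)CC1.[Li+] | intermediate
20 | ethyl (4aR,8aS)-1,1,3,6-tetramethyl-1,4,4a,7,8,8a-hexahydronaphthalene-2-carboxylate | CC1=C[C@H]2CC(C)=C(C(=O)OCC)C(C)(C)[C@H]2CC1 | intermediate
21 | [(4aR,8aS)-1,1,3,6-tetramethyl-1,4,4a,7,8,8a-hexahydronaphthalen-2-yl]methanol | CC1=C[C@H]2CC(C)=C(CO)C(C)(C)[C@H]2CC1 | intermediate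
22 | {[(4aR,8aS)-1,1,3,6-tetramethyl-1,4,4a,7,8,8a-hexahydronaphthalen-2-yl]methyl}triphenylphosphonium bromide | CC1=C[C@H]2CC(C)=C(C[P+](c3ccccc3)(c3ccccc3)c3ccccc3)C(C)(C)[C@H]2CC1.[Br-] | intermediate
23 | (S)-2-methylglycidol, [(2S)-2-methyloxiran-2-yl]methanol | OC[C@@]1(C)CO1 | starting material
24 | (R)-(2-methyloxiran-2-yl)methyl 4-toluenesulfonate | Cc1ccc(cc1)S(=O)(=O)OC[C@@]1(C)CO1 | intermediate
25 | allylmagnesium chloride | C=CC[Mg]Cl | starting material
26 | (R)-2-hydroxy-2-methylhex-5-en-1-yl 4-toluenesulfonate | Cc1ccc(cc1)S(=O)(=O)OC[C@](C)(O)CCC=C | intermediate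
27 | (R)-2-(but-3-en-1-yl)-2-methyloxirane | C=CCC[C@]1(C)CO1 | intermediate
28 | (S)-2-hydroperoxy-2-methylhex-5-en-1-ol | OC[C@](OO)(C)CCC=C | intermediate
29 | tert-butyl({(2S)-2-[(tert-butyldimethylsilyl)peroxy]-2-methylhex-5-en-1-yl}oxy)dimethylsilane | CC(C)(C)[Si](C)(C)OC[C@](OO[Si](C)(C)C(C)(C)C)(C)CCC=C | intermediate
30 | (4S)-5-(tert-butyldimethylsilyloxy)-4-(tert-butyldimethylsilylperoxy)-4-methylpentanal | CC(C)(C)[Si](C)(C)OC[C@](OO[Si](C)(C)C(C)(C)C)(C)CCC=O | intermediate
31 | cis-but-2-ene | C/C=C\C | starting material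
32 | (Z)-crotyldiisopinocampheylborane, Ipc groups from (−)-alpha-pinene | C/C=C\CB([C@H]1C[C@H]2C[C@@H]([C@@H]1C)C2(C)C)[C@H]1C[C@H]2C[C@@H]([C@@H]1C)C2(C)C | intermediate
33 | (3S,4S,7S)-8-(tert-butyldimethylsilyloxy)-7-(tert-butyldimethylsilylperoxy)-3,7-dimethyloct-1-en-4-ol | CC(C)(C)[Si](C)(C)OC[C@](OO[Si](C)(C)C(C)(C)C)(C)CC[C@H](O)[C@@H](C)C=C | intermediate
34 | (3S,4S,7S)-8-(tert-butyldimethylsilyloxy)-7-(tert-butyldimethylsilylperoxy)-3,7-dimethyloct-1-en-4-yl methanesulfonate | CC(C)(C)[Si](C)(C)OC[C@](OO[Si](C)(C)C(C)(C)C)(C)CC[C@H](OS(C)(=O)=O)[C@@H](C)C=C | intermediate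
35 | tert-butyl({(3S,6R)-6-[(2S)-but-3-en-2-yl]-3-methyl-1,2-dioxan-3-yl}methoxy)dimethylsilane | CC(C)(C)[Si](C)(C)OC[C@]1(C)CC[C@H]([C@@H](C)C=C)OO1 | intermediate
36 | [(3S,6R)-6-[(2S)-but-3-en-2-yl]-3-methyl-1,2-dioxan-3-yl]methanol | OC[C@]1(C)CC[C@H]([C@@H](C)C=C)OO1 | intermediate
37 | (2R)-2-[(3R,6S)-6-(hydroxymethyl)-6-methyl-1,2-dioxan-3-yl]propanal | OC[C@]1(C)CC[C@H]([C@@H](C)C=O)OO1 | intermediate
38 | (2R)-2-[(3R,6S)-6-(hydroxymethyl)-6-methyl-1,2-dioxan-3-yl]propanoic acid | OC[C@]1(C)CC[C@H]([C@@H](C)C(=O)O)OO1 | intermediate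
39 | methyl (2R)-2-[(3R,6S)-6-(hydroxymethyl)-6-methyl-1,2-dioxan-3-yl]propanoate | OC[C@]1(C)CC[C@H]([C@@H](C)C(=O)OC)OO1 | intermediate
40 | methyl (2R)-2-[(3R,6S)-6-formyl-6-methyl-1,2-dioxan-3-yl]propanoate | O=C[C@]1(C)CC[C@H]([C@@H](C)C(=O)OC)OO1 | intermediate
41 | {[(4aR,8aS)-1,1,3,6-tetramethyl-1,4,4a,7,8,8a-hexahydronaphthalen-2-yl]methylidene}triphenylphosphorane | CC1=C[C@H]2CC(C)=C(C=P(c3ccccc3)(c3ccccc3)c3ccccc3)C(C)(C)[C@H]2CC1 | intermediate
42 | methyl (2R)-2-[(3R,6S)-6-methyl-6-{2-[(4aR,8aS)-1,1,3,6-tetramethyl-1,4,4a,7,8,8a-hexahydronaphthalen-2-yl]ethenyl}-1,2-dioxan-3-yl]propanoate (E/Z) | CC1=C[C@H]2CC(C)=C(C=C[C@]3(C)CC[C@H]([C@@H](C)C(=O)OC)OO3)C(C)(C)[C@H]2CC1 | intermediate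
43 | methyl (2R)-2-[(3R,6R)-6-methyl-6-{2-[(4aR,8aS)-1,1,3,6-tetramethyl-1,4,4a,7,8,8a-hexahydronaphthalen-2-yl]ethyl}-1,2-dioxan-3-yl]propanoate | CC1=C[C@H]2CC(C)=C(CC[C@]3(C)CC[C@H]([C@@H](C)C(=O)OC)OO3)C(C)(C)[C@H]2CC1 | intermediate
44 | (2R)-2-[(3R,6R)-6-methyl-6-{2-[(4aR,8aS)-1,1,3,6-tetramethyl-1,4,4a,7,8,8a-hexahydronaphthalen-2-yl]ethyl}-1,2-dioxan-3-yl]propanoic acid | CC1=C[C@H]2CC(C)=C(CC[C@]3(C)CC[C@H]([C@@H](C)C(=O)O)OO3)C(C)(C)[C@H]2CC1 | target

Total step count: 27.
Longest linear sequence: 15 steps (steps 1, 2, 4–13, 25–27); the dioxane branch runs 14 steps (steps 14–27).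

Steps most likely to fail

1. Step 11 (Proposed new method).
- What may go wrong: conjugate addition may succeed while the crowded carbanion adds too slowly to the ketone. Alternatively, the cuprate may attack the ketone or remove the C8a proton.
- Fallback: separate the two events with known reactions, setting out from 16, where the ketone is still masked.
 - Me2CuLi addition and protonation gives the saturated silyl-protected phosphonoacetate F1.
 - HF·pyridine gives the alcohol F2.
 - Dess–Martin oxidation gives the keto phosphonate F3.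
 - A classical base-mediated intramolecular Horner–Wadsworth–Emmons closure (NaH in hot THF, or K2CO3/18-crown-6 in toluene) comes back to the route at 20.

2. Step 16.
- What may go wrong: the activated oxirane may ionise partly before attack, which erodes the configuration at the tertiary carbon. Traces of water may also compete with H2O2.
- Fallback: give up stereospecific C–O formation and rely on separation, setting out from 27.
 - Et2Al(TMP) isomerises the epoxide to the allylic alcohol 2-methylidenehex-5-en-1-ol F4.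
 - Mukaiyama–Isayama peroxysilylation (Co(thd)2, O2, Et3SiH) attacks the 1,1-disubstituted alkene first and gives the racemic triethylsilyl peroxide F5.
 - HF·pyridine comes back to the route at 28, now racemic.
 - After the reagent-controlled step 19 the two epimers at the peroxide carbon are diastereomers and are parted by chromatography at 33 or 36.

3. Step 21.
- What may go wrong: E2 loss of the mesylate towards the conjugated diene, or substitution by fluoride, may outrun ring closure.
- Fallback: change the C–O bond formation from substitution to conjugate addition, setting out from 30.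
 - Wittig reaction with Ph3P=C(CH3)CO2CH3 gives the E-enoate F6.
 - TBAF releases the peroxide anion, which closes by the known 6-exo-trig oxa-Michael addition of hydroperoxy enoates.
 - Chromatographic separation of the side-chain diastereomers gives the silyl-protected dioxane ester F7.
 - HF·pyridine comes back to the route at 39.

Further compounds
F1 | step 11 | ethyl 2-(diethoxyphosphoryl)-3-{(1S,2R)-2-[(2S)-2-(tert-butyldimethylsilyloxy)propyl]-4-methylcyclohex-3-en-1-yl}-3-methylbutanoate (epimers at C2) | CC1=C[C@@H](C[C@H](C)O[Si](C)(C)C(C)(C)C)[C@@H](C(C)(C)C(C(=O)OCC)P(=O)(OCC)OCC)CC1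
F2 | step 11 | ethyl 2-(diethoxyphosphoryl)-3-{(1S,2R)-2-[(2S)-2-hydroxypropyl]-4-methylcyclohex-3-en-1-yl}-3-methylbutanoate (epimers at C2) | CC1=C[C@@H](C[C@H](C)O)[C@@H](C(C)(C)C(C(=O)OCC)P(=O)(OCC)OCC)CC1
F3 | step 11 | ethyl 2-(diethoxyphosphoryl)-3-methyl-3-[(1S,2R)-4-methyl-2-(2-oxopropyl)cyclohex-3-en-1-yl]butanoate (epimers at C2) | CC1=C[C@@H](CC(C)=O)[C@@H](C(C)(C)C(C(=O)OCC)P(=O)(OCC)OCC)CC1
F4 | step 16 | 2-methylidenehex-5-en-1-ol | C=CCCC(=C)CO
F5 | step 16 | 2-methyl-2-(triethylsilylperoxy)hex-5-en-1-ol (racemic) | C=CCCC(C)(CO)OO[Si](CC)(CC)CC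
F6 | step 21 | methyl (2E,6S)-7-(tert-butyldimethylsilyloxy)-6-(tert-butyldimethylsilylperoxy)-2,6-dimethylhept-2-enoate | CC(C)(C)[Si](C)(C)OC[C@](OO[Si](C)(C)C(C)(C)C)(C)CC/C=C(\C)C(=O)OC
F7 | step 21 | methyl (2R)-2-[(3R,6S)-6-(tert-butyldimethylsilyloxymethyl)-6-methyl-1,2-dioxan-3-yl]propanoate | CC(C)(C)[Si](C)(C)OC[C@]1(C)CC[C@H]([C@@H](C)C(=O)OC)OO1
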